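## Retrosynthetic overview

1. Target ⇐ C3,C9,C12-triol (formate on the primary OH first, then both acetates) ⇐ cis-fused bicyclic enone by 1,2-reduction, which sets C3.
2. Bicyclic enone ⇐ acyclic formyl enone in one flask: enamine Michael addition C6→C1 closes ring B first, aldol condensation C4→C5 closes ring A second; this sets C1 and C6.
3. Formyl enone ⇐ cross-metathesis of a syn homoallylic alcohol with ethyl vinyl ketone ⇐ (Z)-crotylboration of a β,γ-unsaturated aldehyde, which sets C9 and C10.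
4. That aldehyde ⇐ geometrically defined tetrasubstituted allylic alcohol ⇐ hydroxyl-directed anti-carbomagnesiation/allylation of 5,5-diethoxypent-2-yn-1-ol ⇐ 4,4-diethoxybut-1-yne + formaldehyde.

Assumption: atom labels C1–C15 in the comments are the cadinane positions of the target (ring A = C1–C6 with C3-OAc and C4=C5; ring B = C1, C6–C10 with C7=C11, C9-OAc and C10-Me; C12 carries the formate); O- or C-metalated forms that only precede work-up are not numbered, except 4 and 10.

## Route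

Step 1
Reactants: 1 4,4-diethoxybut-1-yne
Product: 2 5,5-diethoxypent-2-yn-1-ol
Conditions: n-BuLi, THF, −78 °C; (CH2O)n, −78 °C → rt; H2O
Reagents that add atoms: paraformaldehyde (formaldehyde unit), C=O
Why: Acetylide addition to formaldehyde (alkyne hydroxymethylation) installs C12 with the free propargylic OH needed to direct step 2; no stereocentre is formed.

Step 2
Reactants: 2 5,5-diethoxypent-2-yn-1-ol; 3 allyl bromide
Product: 5 (2E)-3-(2,2-diethoxyethyl)-2-methylhexa-2,5-dien-1-ol, via magnesium chelate 4 (not isolated)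
Conditions: MeMgBr (4 equiv), CuI (10 mol%), THF, −10 °C → rt; then 3, −20 °C → rt; H2O
Reagents that add atoms: methylmagnesium bromide, C[Mg]Br
Why: Copper-catalysed, alkoxide-directed anti-carbomagnesiation of a 2-alkyn-1-ol puts methyl on the carbon next to CH2O and magnesium on the distal carbon inside the five-membered chelate 4, and allylation with retention then leaves the allyl group cis to CH2OH and the acetal arm cis to CH3, which is the C7=C11 geometry of the target.

Step 3
Reactants: 5 (2E)-3-(2,2-diethoxyethyl)-2-methylhexa-2,5-dien-1-ol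
Product: 6 tert-butyl{[(2E)-3-(2,2-diethoxyethyl)-2-methylhexa-2,5-dien-1-yl]oxy}dimethylsilane
Conditions: TBSCl, imidazole, CH2Cl2, 0 °C → rt
Reagents that add atoms: tert-butyldimethylsilyl chloride, CC(C)(C)[Si](C)(C)Cl
Why: Silyl ether formation masks the C12 hydroxyl so that the aldehyde made in step 4 stays open-chain (no lactol) for the low-temperature crotylboration.

Step 4
Reactants: 6 tert-butyl{[(2E)-3-(2,2-diethoxyethyl)-2-methylhexa-2,5-dien-1-yl]oxy}dimethylsilane
Product: 8 (3E)-5-[(tert-butyldimethylsilyl)oxy]-3-(2,2-diethoxyethyl)-4-methylpent-3-enal, via vicinal diol 7 (not isolated)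
Conditions: OsO4 (2 mol%), NaIO4 (4 equiv), 2,6-lutidine, dioxane/H2O (3:1), 0 °C → rt
Reagents that add atoms: osmium tetroxide, O=[Os](=O)(=O)=O (oxygen donor to C9, regenerated by sodium periodate, [Na+].[O-]I(=O)(=O)=O)
Why: Lemieux–Johnson oxidative cleavage, in which catalytic OsO4 is expected to dihydroxylate the unhindered monosubstituted alkene in preference to the hindered tetrasubstituted allylic-ether alkene and periodate cleaves diol 7, while the lutidine buffer keeps acetal and silyl ether intact.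

Step 5
Reactants: 8 (3E)-5-[(tert-butyldimethylsilyl)oxy]-3-(2,2-diethoxyethyl)-4-methylpent-3-enal; 9 cis-but-2-ene
Product: 11 (3R,4R,6E)-8-[(tert-butyldimethylsilyl)oxy]-6-(2,2-diethoxyethyl)-3,7-dimethylocta-1,6-dien-4-ol, via (Z)-crotyldiisopinocampheylborane 10 (not isolated)
Conditions: 9, KOt-Bu, n-BuLi, THF, −78 → −45 °C; (−)-Ipc2BOMe, −78 °C; BF3·OEt2; 8, −78 °C; NaOH, H2O2, 0 °C → rt
Reagents that add atoms: none
Why: Brown asymmetric crotylboration through a closed chair transition state, in which the Z-crotyl geometry gives the syn C9-OH/C10-Me relationship and the (+)-α-pinene-derived Ipc groups select the aldehyde face that gives 9R,10R.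

Step 6
Reactants: 11 (3R,4R,6E)-8-[(tert-butyldimethylsilyl)oxy]-6-(2,2-diethoxyethyl)-3,7-dimethylocta-1,6-dien-4-ol; 12 ethyl vinyl ketone (pent-1-en-3-one)
Product: 13 (4E,6R,7R,9E)-11-[(tert-butyldimethylsilyl)oxy]-9-(2,2-diethoxyethyl)-7-hydroxy-6,10-dimethylundeca-4,9-dien-3-one
Conditions: second-generation Hoveyda–Grubbs catalyst (5 mol%), 12 (4 equiv), CH2Cl2, 40 °C
Reagents that add atoms: none
Why: Olefin cross-metathesis of the terminal alkene with an electron-poor vinyl ketone gives the E-enone (C1=C2–C3=O with the C4/C15 ethyl group), the tetrasubstituted alkene is inert to the catalyst and C9/C10 are untouched.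

Step 7
Reactants: 13 (4E,6R,7R,9E)-11-[(tert-butyldimethylsilyl)oxy]-9-(2,2-diethoxyethyl)-7-hydroxy-6,10-dimethylundeca-4,9-dien-3-one
Product: 16 (4aS,5E,7R,8R,8aS)-7-hydroxy-5-(1-hydroxypropan-2-ylidene)-3,8-dimethyl-4a,5,6,7,8,8a-hexahydronaphthalen-2(1H)-one, via hydroxy aldehyde 14 (not isolated), via keto aldehyde 15 (not isolated)
Conditions: AcOH/THF/H2O (3:1:1), 30 °C; evaporate; pyrrolidine (0.3 equiv), AcOH (0.6 equiv), CH2Cl2 (0.02 M), 0 → 35 °C
Reagents that add atoms: none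
Why: Acid hydrolysis removes the silyl ether and the acetal to give 14 (resting as its C9-O lactol), and pyrrolidinium acetate then drives an enamine intramolecular Michael addition (6-exo, C6→C1, ring B, giving 15) followed by a Robinson-type intramolecular aldol condensation (C4→C5, ring A); in the chair transition state C9-OH and C10-Me are equatorial, the enone arm at C1 goes equatorial (trans to C10-Me), and allylic 1,3-strain between the C13 methyl and the s-trans dienamine forces the formyl carbon on C6 axial, which gives the cis ring fusion (1S,6S), while the aldehyde oxygen delivered by water leaves again as water.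

Step 8
Reactants: 16 (4aS,5E,7R,8R,8aS)-7-hydroxy-5-(1-hydroxypropan-2-ylidene)-3,8-dimethyl-4a,5,6,7,8,8a-hexahydronaphthalen-2(1H)-one
Product: 17 (2R,4aS,5E,7R,8R,8aS)-5-(1-hydroxypropan-2-ylidene)-3,8-dimethyl-1,2,4a,5,6,7,8,8a-octahydronaphthalene-2,7-diol
Conditions: NaBH4, CeCl3·7H2O, MeOH, −78 °C
Reagents that add atoms: none
Why: Luche 1,2-reduction of the enone, in which hydride attacks the convex face of the cis-fused bicycle (anti to ring B, whose C10 is axial on ring A) so that the new C3-OH is cis to C10 (3R).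

Step 9
Reactants: 17 (2R,4aS,5E,7R,8R,8aS)-5-(1-hydroxypropan-2-ylidene)-3,8-dimethyl-1,2,4a,5,6,7,8,8a-octahydronaphthalene-2,7-diol
Product: 18 (2E)-2-[(3R,4R,4aS,6R,8aS)-3,6-dihydroxy-4,7-dimethyl-3,4,4a,5,6,8a-hexahydronaphthalen-1(2H)-ylidene]propyl formate
Conditions: acetic formic anhydride (1.05 equiv), pyridine, CH2Cl2, −40 °C
Reagents that add atoms: acetic formic anhydride, CC(=O)OC=O
Why: Kinetically selective O-formylation (acyl transfer from the mixed anhydride) of the unhindered primary allylic C12-OH in preference to the two hindered secondary alcohols (C3 pseudo-axial next to C4-Me, C9 next to C10-Me).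

Step 10
Reactants: 18 (2E)-2-[(3R,4R,4aS,6R,8aS)-3,6-dihydroxy-4,7-dimethyl-3,4,4a,5,6,8a-hexahydronaphthalen-1(2H)-ylidene]propyl formate
Product: 19 (2E)-2-[(3R,4R,4aS,6R,8aS)-3,6-bis(acetyloxy)-4,7-dimethyl-3,4,4a,5,6,8a-hexahydronaphthalen-1(2H)-ylidene]propyl formate
Conditions: Ac2O, pyridine, DMAP (cat.), CH2Cl2, 0 °C → rt
Reagents that add atoms: acetic anhydride, CC(=O)OC(C)=O
Why: DMAP-catalysed acetylation of both secondary alcohols with retention at C3 and C9, the formate being inert under anhydrous acylation conditions, gives the target.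

## Compound list

1 | 4,4-diethoxybut-1-yne (3-butynal diethyl acetal) | C#CCC(OCC)OCC | starting material
2 | 5,5-diethoxypent-2-yn-1-ol | OCC#CCC(OCC)OCC | intermediate
3 | allyl bromide (3-bromoprop-1-ene) | C=CCBr | starting material
4 | magnesium chelate, 3-(2,2-diethoxyethyl)-4-methyl-2,5-dihydro-1,2-oxamagnesole | CCOC(OCC)CC1=C(C)CO[Mg]1 | intermediate
5 | (2E)-3-(2,2-diethoxyethyl)-2-methylhexa-2,5-dien-1-ol (allyl cis to CH2OH) | OC/C(C)=C(\CC=C)CC(OCC)OCC | intermediate
6 | tert-butyl{[(2E)-3-(2,2-diethoxyethyl)-2-methylhexa-2,5-dien-1-yl]oxy}dimethylsilane | CC(C)(C)[Si](C)(C)OC/C(C)=C(\CC=C)CC(OCC)OCC | intermediate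
7 | (4E)-6-[(tert-butyldimethylsilyl)oxy]-4-(2,2-diethoxyethyl)-5-methylhex-4-ene-1,2-diol (both C2 epimers) | CC(C)(C)[Si](C)(C)OC/C(C)=C(\CC(O)CO)CC(OCC)OCC | intermediate
8 | (3E)-5-[(tert-butyldimethylsilyl)oxy]-3-(2,2-diethoxyethyl)-4-methylpent-3-enal | CC(C)(C)[Si](C)(C)OC/C(C)=C(\CC=O)CC(OCC)OCC | intermediate
9 | cis-but-2-ene | C/C=C\C | starting material
10 | (Z)-crotyldiisopinocampheylborane from (−)-Ipc2BOMe | C/C=C\CB([C@@H]1C[C@@H]2C[C@H]([C@H]1C)C2(C)C)[C@@H]1C[C@@H]2C[C@H]([C@H]1C)C2(C)C | intermediate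
11 | (3R,4R,6E)-8-[(tert-butyldimethylsilyl)oxy]-6-(2,2-diethoxyethyl)-3,7-dimethylocta-1,6-dien-4-ol | CC(C)(C)[Si](C)(C)OC/C(C)=C(\C[C@@H](O)[C@H](C)C=C)CC(OCC)OCC | intermediate
12 | ethyl vinyl ketone (pent-1-en-3-one) | C=CC(=O)CC | starting material
13 | (4E,6R,7R,9E)-11-[(tert-butyldimethylsilyl)oxy]-9-(2,2-diethoxyethyl)-7-hydroxy-6,10-dimethylundeca-4,9-dien-3-one | CC(C)(C)[Si](C)(C)OC/C(C)=C(\C[C@@H](O)[C@H](C)/C=C/C(=O)CC)CC(OCC)OCC | intermediate
14 | (3E,5R,6R,7E)-5-hydroxy-3-(1-hydroxypropan-2-ylidene)-6-methyl-9-oxoundec-7-enal (in equilibrium with its C5/C9-O lactol) | OC/C(C)=C(\C[C@@H](O)[C@H](C)/C=C/C(=O)CC)CC=O | intermediate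
15 | (1R,2E,4R,5R,6R)-4-hydroxy-2-(1-hydroxypropan-2-ylidene)-5-methyl-6-(2-oxobutyl)cyclohexane-1-carbaldehyde | CCC(=O)C[C@@H]1[C@@H](C)[C@H](O)C/C(=C(/C)CO)[C@@H]1C=O | intermediate
16 | (4aS,5E,7R,8R,8aS)-7-hydroxy-5-(1-hydroxypropan-2-ylidene)-3,8-dimethyl-4a,5,6,7,8,8a-hexahydronaphthalen-2(1H)-one | O=C1C[C@@H]2[C@@H](C)[C@H](O)C/C(=C(/C)CO)[C@@H]2C=C1C | intermediate
17 | (2R,4aS,5E,7R,8R,8aS)-5-(1-hydroxypropan-2-ylidene)-3,8-dimethyl-1,2,4a,5,6,7,8,8a-octahydronaphthalene-2,7-diol | O[C@@H]1C[C@@H]2[C@@H](C)[C@H](O)C/C(=C(/C)CO)[C@@H]2C=C1C | intermediate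
18 | (2E)-2-[(3R,4R,4aS,6R,8aS)-3,6-dihydroxy-4,7-dimethyl-3,4,4a,5,6,8a-hexahydronaphthalen-1(2H)-ylidene]propyl formate | O[C@@H]1C[C@@H]2[C@@H](C)[C@H](O)C/C(=C(/C)COC=O)[C@@H]2C=C1C | intermediate
19 | (2E)-2-[(3R,4R,4aS,6R,8aS)-3,6-bis(acetyloxy)-4,7-dimethyl-3,4,4a,5,6,8a-hexahydronaphthalen-1(2H)-ylidene]propyl formate (CNP0262962.1) | CC(=O)O[C@@H]1C[C@@H]2[C@@H](C)[C@H](OC(C)=O)C/C(=C(/C)COC=O)[C@@H]2C=C1C | target

## Step count and risks

Total step count: 10. Longest linear sequence: 10 steps (from 1; compounds 3, 9 and 12 are bought).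

**Step 7 (the two-ring cascade) is the most likely to fail.** The lactol form of 14 may enter the enamine manifold slowly. The dienamine may protonate at C11 and move the C7=C11 double bond into conjugation, and the skipped enone of 16 may isomerise to the linear dienone. Attack through C11 instead of C6 is a further, sterically disfavoured, side path. The fallback sets out from 13, removes the lactol and separates the two ring closures, and comes back at 19:
- Acetylation of 13 (Ac2O, DMAP) gives (4E,6R,7R,9E)-11-[(tert-butyldimethylsilyl)oxy]-9-(2,2-diethoxyethyl)-6,10-dimethyl-3-oxoundeca-4,9-dien-7-yl acetate F1.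
- AcOH/THF/H2O then gives the open-chain aldehyde (4E,6R,7R,9E)-11-hydroxy-6,10-dimethyl-3-oxo-9-(2-oxoethyl)undeca-4,9-dien-7-yl acetate F2, which cannot form a lactol.
- A diphenylprolinol trimethylsilyl ether/benzoic acid catalysed Michael addition at 0 °C (catalyst enantiomer matched to the substrate) gives the isolated keto aldehyde (1R,2R,3R,4R,5E)-4-formyl-5-(1-hydroxypropan-2-ylidene)-2-methyl-3-(2-oxobutyl)cyclohexyl acetate F3.
- A separate aldol condensation with dibenzylammonium trifluoroacetate gives the 9-O-acetyl derivative of enone 16 F4.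
- Luche reduction gives the 9-O-acetyl derivative of triol 17 F5.
- Formylation of the primary alcohol gives the 9-acetate 12-formate with free C3-OH F6, and acetylation of F6 gives 19.

**Step 4 (oxidative cleavage) may fail on chemoselectivity.** OsO4 may also attack the electron-rich tetrasubstituted alkene. The fallback sets out from 2, avoids alkene cleavage by bringing in C8–C9 at the carboxyl oxidation level, and comes back at 8:
- The same carbomagnesiation of 2 is quenched with I2 to give (2Z)-5,5-diethoxy-3-iodo-2-methylpent-2-en-1-ol F7.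
- TBSCl/imidazole gives tert-butyl{[(2Z)-5,5-diethoxy-3-iodo-2-methylpent-2-en-1-yl]oxy}dimethylsilane F8.
- Negishi coupling with the Reformatsky reagent BrZnCH2CO2Et (Pd(PPh3)4, THF, 60 °C) gives ethyl (3Z)-5-[(tert-butyldimethylsilyl)oxy]-3-(2,2-diethoxyethyl)-4-methylpent-3-enoate F9 with retention of geometry.
- i-Bu2AlH at −78 °C reduces F9 to 8.

**Step 9 (selective formylation) may give mixtures.** Formyl transfer to one of three free hydroxyls may also give bis-formates. The fallback sets out from 17, replaces kinetic discrimination by temporary protection, and comes back at 19: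
- Primary-selective silylation (TBSCl, imidazole, −20 °C) gives the 12-O-tert-butyldimethylsilyl ether of triol 17 F10.
- Ac2O/DMAP gives the 3,9-diacetate 12-O-tert-butyldimethylsilyl ether F11.
- HF·pyridine gives the 3,9-diacetate with free C12-OH F12.
- Formylation of F12 (acetic formic anhydride, pyridine) gives 19.

Further compounds

F1 | step 7 | (4E,6R,7R,9E)-11-[(tert-butyldimethylsilyl)oxy]-9-(2,2-diethoxyethyl)-6,10-dimethyl-3-oxoundeca-4,9-dien-7-yl acetate | CC(C)(C)[Si](C)(C)OC/C(C)=C(\C[C@@H](OC(C)=O)[C@H](C)/C=C/C(=O)CC)CC(OCC)OCC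
F2 | step 7 | (4E,6R,7R,9E)-11-hydroxy-6,10-dimethyl-3-oxo-9-(2-oxoethyl)undeca-4,9-dien-7-yl acetate | OC/C(C)=C(\C[C@@H](OC(C)=O)[C@H](C)/C=C/C(=O)CC)CC=O
F3 | step 7 | (1R,2R,3R,4R,5E)-4-formyl-5-(1-hydroxypropan-2-ylidene)-2-methyl-3-(2-oxobutyl)cyclohexyl acetate | CCC(=O)C[C@@H]1[C@@H](C)[C@H](OC(C)=O)C/C(=C(/C)CO)[C@@H]1C=O
F4 | step 7 | 9-O-acetyl derivative of enone 16 | O=C1C[C@@H]2[C@@H](C)[C@H](OC(C)=O)C/C(=C(/C)CO)[C@@H]2C=C1C
F5 | step 7 | 9-O-acetyl derivative of triol 17 | O[C@@H]1C[C@@H]2[C@@H](C)[C@H](OC(C)=O)C/C(=C(/C)CO)[C@@H]2C=C1C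
F6 | step 7 | 9-acetate 12-formate with free C3-OH | O[C@@H]1C[C@@H]2[C@@H](C)[C@H](OC(C)=O)C/C(=C(/C)COC=O)[C@@H]2C=C1C
F7 | step 4 | (2Z)-5,5-diethoxy-3-iodo-2-methylpent-2-en-1-ol | OC/C(C)=C(\I)CC(OCC)OCC
F8 | step 4 | tert-butyl{[(2Z)-5,5-diethoxy-3-iodo-2-methylpent-2-en-1-yl]oxy}dimethylsilane | CC(C)(C)[Si](C)(C)OC/C(C)=C(\I)CC(OCC)OCC
F9 | step 4 | ethyl (3Z)-5-[(tert-butyldimethylsilyl)oxy]-3-(2,2-diethoxyethyl)-4-methylpent-3-enoate | CCOC(=O)C/C(=C(/C)CO[Si](C)(C)C(C)(C)C)CC(OCC)OCC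
F10 | step 9 | 12-O-tert-butyldimethylsilyl ether of triol 17 | O[C@@H]1C[C@@H]2[C@@H](C)[C@H](O)C/C(=C(/C)CO[Si](C)(C)C(C)(C)C)[C@@H]2C=C1C
F11 | step 9 | 3,9-diacetate 12-O-tert-butyldimethylsilyl ether | CC(=O)O[C@@H]1C[C@@H]2[C@@H](C)[C@H](OC(C)=O)C/C(=C(/C)CO[Si](C)(C)C(C)(C)C)[C@@H]2C=C1C
F12 | step 9 | 3,9-diacetate with free C12-OH | CC(=O)O[C@@H]1C[C@@H]2[C@@H](C)[C@H](OC(C)=O)C/C(=C(/C)CO)[C@@H]2C=C1C
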